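The ratio [reagent]/[left-handed substrate] is what I watch in this kinetic resolution. Both fall together by what is made, and in amber at 240 min left-handed substrate plus left-handed product reads 50.1%. If the rate goes as working catalyst times both concentrations, the logarithm of this ratio, taken from its starting value, advances with working catalyst times time. I call that logarithm the clock.

| flask | left-handed substrate | right-handed substrate | reagent | catalyst | remark | time |
|---|---|---|---|---|---|---|
| amber | 1 M | 1 M | 1.2 equiv | 0.1 mol% | the very flask that is asked about, followed so far |  |
| ochre | 1 M | 1 M | 1.2 equiv | 0.2 mol% | run made earlier |  |
| flask | 1.0 M | 1.0 M | 1.20 equiv | 0.1 mol% |  | 4.0 h |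

| run | time / min | left-handed product / % | left-handed substrate / % |
|---|---|---|---|
| amber | 20.0 | 14.7 | 34.7 |
| amber | 60.0 | 19.3 | 30.3 |
| amber | 120 | 21.9 | 27.8 |
| amber | 180 | 24.7 | 26.7 |
| amber | 240 | 24.6 | 25.5 |
| ochre | 2.00 | 5.0 | 43.6 |
| ochre | 4.00 | 10.0 | 40.5 |
| ochre | 8.00 | 15.3 | 34.8 |
| ochre | 12.0 | 20.2 | 31.0 |
| ochre | 25.0 | 24.8 | 25.7 |

(each reading ± 0.5 percentage points)

- left-handed product, in percent of the left-handed substrate and right-handed substrate together first charged, at 4.0 h
- the option that brings most further left-handed product ("none" if no option brings more than 2 percentage points) (noon / spring / midnight / none)
- left-handed product present, with what was taken out counted in, in percent of the left-handed substrate and right-handed substrate together first charged, after spring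
- left-handed product present, with what was taken out counted in, in percent of the left-handed substrate and right-handed substrate together first charged, after midnight

- noon: at 4.0 h take out 90% of the left-handed product then present, then wait 4.0 h
- spring: at 4.0 h add catalyst, 100% of the amount charged, then wait 4.0 h
- midnight: change nothing and wait 4.0 h more

- catalyst is single-handed; left-handed substrate and right-handed substrate are mirror images of each other, charged as a racemate, each of them at the stated concentration
- left-handed product taken out counts as made
- the numbers in the tables scatter by 0.5 percentage points (one standard deviation)
- additions bring no volume worth counting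

In amber, the flask asked about, I average product with substrate loss, and the clock reads 0.101 at 60.0 min and 0.149 at 240 min. So its late pace, the clock's advance per hour after the early rush, is 0.0159 h⁻¹, and the rush itself is worth 0.0853. My own figure for amber at 4.0 h is 24.6%. Ochre, with 0.2 mol% of catalyst, reads 0.149 at 25.0 min, and amber, with 0.1 mol%, reads 0.0690 at 20.0 min; ochre's reading is about twice amber's, and although the two times differ, which makes the comparison a rough one, I take the clock to follow the catalyst charged and to need no term for product.

Waiting adds 0.0638 to the clock, and turning that back into amounts gives 29.4%. Taking out product leaves the ratio where it stands, so I reckon noon equal to midnight. Adding catalyst, as I reckon it, brings a second rush and a pace twice the late one, which gives 36.2%, so I choose spring.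

The forecast, reading the plateau as “a reversible step”, gives 24.7% now, noon as best, 25.2% after spring and 25% after midnight, and so differs from me on the choice and on both amounts.

The flask gives 25.5% now and spring as best, with 37.2% after spring, a gain of 12 percentage points, and 30.7% after midnight, a gain of 5.3 points, while noon gains 5.3 points.

    catalyst ⇌ dormant form (K = 17.0, k = 0.0620 min⁻¹)
    reagent + catalyst + left-handed substrate → catalyst + left-handed product (k = 28.9 M⁻² min⁻¹)
    reagent + catalyst + right-handed substrate → catalyst + right-handed product (k = 0.214 M⁻² min⁻¹)

In the flask, catalyst stands at 5.59% of its charge after 120 min and at 5.56% after 240 min, with the dormant form at 94.4%. Read through the clock, midnight advances it by 0.0763 and spring by 0.234. For the neighbouring flask, read at 1.5 h, the late pace 0.0159 h⁻¹ carries the clock on from 0.101 to 0.109, which means 20.5% of left-handed product, and that flask holds 20.7%.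

The readings are calculated from invented constants.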